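**Remark on the chemistry:** the SMILES is read as the (2S)-flavanone carrying an (E)-geranyl group on C6 (flavanone numbering; chain carbons C1''–C10''). Benzyltrimethylammonium dichloroiodate and (S)-MeO-F12-BIPHEP are taken as purchasable.

## Retrosynthetic overview

- Last disconnection C6–C1'' (A-ring carbon to the geranyl CH2): (S)-6-iodo-5-hydroxy-7,3',4'-trimethoxyflavanone plus geranyl acetate. Two electrophilic carbons are joined by nickel-catalysed reductive cross-electrophile coupling on the unprotected phenol, so the target is released directly.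
- Enabling feature: the C5 hydroxyl, chelated to the C4 carbonyl of the pyranone ring, is ortho only to C6 (C8 lies between ring oxygen O1 and the 7-OMe). It steers iodination to C6, turning the innately nucleophilic A-ring carbon into an electrophile, and holds its proton away from C6 during coupling. The fully substituted C3'' terminus of the geranyl unit forces bond formation at C1'' with the E alkene intact.
- C2 stereocentre: Rh-catalysed asymmetric 1,4-addition of 3,4-dimethoxyphenylboronic acid to the 6-iodochromone (5-OH masked as MOM for this step only).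
- Ring order: A and B rings are bought. The pyranone ring is closed first (enaminone annulation of the symmetric 2',6'-dihydroxy-4'-methoxyacetophenone), then C6–I, then the B ring at C2, and the C10 chain last.

Key step: step 6

## Route

Step 1
Reactants: 1 2',6'-dihydroxy-4'-methoxyacetophenone
Product: 3 5-hydroxy-7-methoxy-4H-chromen-4-one, via enaminone 2 (not isolated)
Conditions: DMF–DMA (2.5 equiv), toluene, 95 °C; evaporate; AcOH, 90 °C
Reagents that add atoms: N,N-dimethylformamide dimethyl acetal, COC(OC)N(C)C
Why: Enaminone chromone annulation: DMF–DMA condenses at the acetyl CH3, and in acid one phenol adds 6-endo to the β-carbon with loss of dimethylamine; the two phenols of 1 are equivalent by symmetry, so only one chromone can form.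

Step 2
Reactants: 3 5-hydroxy-7-methoxy-4H-chromen-4-one
Product: 4 5-hydroxy-6-iodo-7-methoxy-4H-chromen-4-one
Conditions: BnMe3N·ICl2 (1.05 equiv), CaCO3, CH2Cl2/MeOH, 20 °C
Reagents that add atoms: benzyltrimethylammonium dichloroiodate, C[N+](C)(C)Cc1ccccc1.Cl[I-]Cl
Why: Electrophilic aromatic iodination ortho to the chelated 5-OH, the site selectivity known for 5-hydroxy-7-alkoxy chromone-type rings (with a 5-O-alkyl group attack would shift to C8); CaCO3 takes up the HCl.

Step 3
Reactants: 4 5-hydroxy-6-iodo-7-methoxy-4H-chromen-4-one
Product: 5 6-iodo-7-methoxy-5-(methoxymethoxy)-4H-chromen-4-one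
Conditions: NaH (1.3 equiv), MOMCl (1.5 equiv), DMF, 0 °C to rt
Reagents that add atoms: chloromethyl methyl ether (MOMCl), COCCl
Why: Williamson-type O-alkylation of the sodium phenoxide with the small, highly reactive chloromethyl ether; the MOM group removes the peri-hydroxy ketone chelate, which would bind rhodium like an acetylacetonate in step 4.

Step 4
Reactants: 5 6-iodo-7-methoxy-5-(methoxymethoxy)-4H-chromen-4-one; 6 3,4-dimethoxyphenylboronic acid
Product: 7 (2S)-2-(3,4-dimethoxyphenyl)-6-iodo-7-methoxy-5-(methoxymethoxy)-2,3-dihydro-4H-chromen-4-one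
Conditions: [Rh(OH)((S)-MeO-F12-BIPHEP)]2 (3 mol% Rh), 6 (2.5 equiv), CH2Cl2/H2O (10:1), 25 °C
Reagents that add atoms: none
Why: Rh-catalysed asymmetric 1,4-addition of an arylboronic acid (Hayashi–Miyaura reaction): the aryl–Rh species inserts the C2=C3 bond of the chromone on the enantioface selected by the (S)-biaryl bisphosphine, which should give 2S by the same facial sense that leads from cyclohexenone to (S)-3-arylcyclohexanones with (S)-BINAP (the ligand antipode would be taken if analysis showed the opposite), and water protonates the rhodium enolate before it can open the ring.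

Step 5
Reactants: 7 (2S)-2-(3,4-dimethoxyphenyl)-6-iodo-7-methoxy-5-(methoxymethoxy)-2,3-dihydro-4H-chromen-4-one
Product: 8 (2S)-2-(3,4-dimethoxyphenyl)-5-hydroxy-6-iodo-7-methoxy-2,3-dihydro-4H-chromen-4-one
Conditions: HCl (1 M in MeOH), THF, 25 °C
Reagents that add atoms: none
Why: Acid-catalysed acetal exchange with methanol (MOM cleavage), fast for the ether peri to the C4 carbonyl; the aryl iodide, the methyl ethers and the C2 centre are expected to be stable to dilute acid at room temperature.

Step 6
Reactants: 8 (2S)-2-(3,4-dimethoxyphenyl)-5-hydroxy-6-iodo-7-methoxy-2,3-dihydro-4H-chromen-4-one; 9 geranyl acetate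
Product: 10 (2S)-2-(3,4-dimethoxyphenyl)-6-[(2E)-3,7-dimethylocta-2,6-dien-1-yl]-5-hydroxy-7-methoxy-2,3-dihydro-4H-chromen-4-one
Conditions: NiBr2·glyme (10 mol%), dtbbpy (10 mol%), Zn dust (2.5 equiv), 9 (2 equiv), DMA/THF, 40 °C
Reagents that add atoms: none
Why: Ni(0)–dtbbpy adds oxidatively to the C6–I bond and ionises geranyl acetate to an η3-geranylnickel species, zinc reduces the Ni(II) intermediates so that aryl and allyl meet on one nickel centre, and C(sp2)–C(sp3) reductive elimination forms C6–C1''. The closest known reaction type is the nickel-catalysed reductive cross-electrophile coupling of aryl halides with allylic acetates, which gives linear (E)-allylarenes. No ring is closed and no stereocentre is created; C2 is expected to stay intact because the medium contains no base that could open the pyranone ring by E1cB. The site is fixed by the iodine; linear coupling and retention of the E alkene follow from the geranyl unit itself, since bond formation at, or nickel σ-bonding to, the fully substituted C3'' is disfavoured next to a 2,6-dioxygenated aryl group. Cross- rather than homo-coupling is secured by the different activation modes of the two electrophiles and by an excess of the acetate, which unlike an allylic halide is inert to zinc itself, so no configurationally labile geranylzinc is formed. The free 5-OH is tolerated because its proton sits in the six-membered chelate with C4=O and points away from C6, and its small size keeps the flank of the C–I bond open.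

## Compound list

1 | 2',6'-dihydroxy-4'-methoxyacetophenone | CC(=O)c1c(O)cc(OC)cc1O | starting material
2 | (E)-1-(2,6-dihydroxy-4-methoxyphenyl)-3-(dimethylamino)prop-2-en-1-one | CN(C)/C=C/C(=O)c1c(O)cc(OC)cc1O | intermediate
3 | 5-hydroxy-7-methoxy-4H-chromen-4-one | COc1cc(O)c2c(c1)OC=CC2=O | intermediate
4 | 5-hydroxy-6-iodo-7-methoxy-4H-chromen-4-one | COc1cc2OC=CC(=O)c2c(O)c1I | intermediate
5 | 6-iodo-7-methoxy-5-(methoxymethoxy)-4H-chromen-4-one | COCOc1c(I)c(OC)cc2OC=CC(=O)c12 | intermediate
6 | 3,4-dimethoxyphenylboronic acid | COc1ccc(B(O)O)cc1OC | starting material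
7 | (2S)-2-(3,4-dimethoxyphenyl)-6-iodo-7-methoxy-5-(methoxymethoxy)-2,3-dihydro-4H-chromen-4-one | COc1ccc([C@@H]2CC(=O)c3c(cc(OC)c(I)c3OCOC)O2)cc1OC | intermediate
8 | (2S)-2-(3,4-dimethoxyphenyl)-5-hydroxy-6-iodo-7-methoxy-2,3-dihydro-4H-chromen-4-one | COc1ccc([C@@H]2CC(=O)c3c(cc(OC)c(I)c3O)O2)cc1OC | intermediate
9 | geranyl acetate, (2E)-3,7-dimethylocta-2,6-dien-1-yl acetate | CC(=O)OC/C=C(\C)CCC=C(C)C | starting material
10 | (2S)-2-(3,4-dimethoxyphenyl)-6-[(2E)-3,7-dimethylocta-2,6-dien-1-yl]-5-hydroxy-7-methoxy-2,3-dihydro-4H-chromen-4-one | COc1ccc([C@@H]2CC(=O)c3c(cc(OC)c(C/C=C(\C)CCC=C(C)C)c3O)O2)cc1OC | target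

## Step count and risks

Total step count: 6. Longest linear sequence: 6 steps (1 to 10).

Steps most likely to fail:

1. Step 6. The congested aryl–nickel intermediate may be captured too slowly, so that protodeiodination and geranyl homocoupling take over, or π-allyl isomerisation may erode the E geometry. Fallback: setting out from 8, a Stille coupling (Pd2(dba)3, AsPh3, CuI, DMF, 60 °C, no base) with tributyl(geranyl)stannane F1, itself to be made from geranyl chloride and Bu3SnLi, replaces the union of two electrophiles by an electrophile–nucleophile pairing and comes back to the route at 10.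

2. Step 2. Iodination may lose site selectivity (attack at C8, double iodination, or reaction at the C2=C3 enol ether). Fallback: setting out from 1, the iodine is introduced while the ring is still symmetric (NIS, MeCN, 0 °C), which can give only 1-(2,6-dihydroxy-3-iodo-4-methoxyphenyl)ethan-1-one F2. Condensation with DMF–DMA should give the enaminone F3, and acid-mediated ring closure is expected to go through the phenol remote from iodine, because the more acidic, iodine-flanked phenol is the one held in the hydrogen bond to the ketone. This returns to the route at 4.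

3. Step 4. Rh(I) may insert into the C–I bond (catalyst loss, deiodination), or the rhodium enolate may open to the chalcone by β-alkoxide elimination and reclose without control, lowering the enantiomeric purity. Fallback: setting out from 3, the stereocentre is set before any halogen is present. MOM protection should give 7-methoxy-5-(methoxymethoxy)-4H-chromen-4-one F4, and the same Rh-catalysed arylation with 6 should give (2S)-2-(3,4-dimethoxyphenyl)-7-methoxy-5-(methoxymethoxy)-2,3-dihydro-4H-chromen-4-one F5. Acidic methanolysis then leads to (2S)-2-(3,4-dimethoxyphenyl)-5-hydroxy-7-methoxy-2,3-dihydro-4H-chromen-4-one F6, and chelation-directed iodination (BnMe3N·ICl2, CaCO3) of F6 comes back to the route at 8.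

## Further compounds

F1 | step 6 | tributyl[(2E)-3,7-dimethylocta-2,6-dien-1-yl]stannane | CCCC[Sn](CCCC)(CCCC)C/C=C(\C)CCC=C(C)C
F2 | step 2 | 1-(2,6-dihydroxy-3-iodo-4-methoxyphenyl)ethan-1-one | CC(=O)c1c(O)cc(OC)c(I)c1O
F3 | step 2 | (E)-1-(2,6-dihydroxy-3-iodo-4-methoxyphenyl)-3-(dimethylamino)prop-2-en-1-one | CN(C)/C=C/C(=O)c1c(O)cc(OC)c(I)c1O
F4 | step 4 | 7-methoxy-5-(methoxymethoxy)-4H-chromen-4-one | COCOc1cc(OC)cc2OC=CC(=O)c12
F5 | step 4 | (2S)-2-(3,4-dimethoxyphenyl)-7-methoxy-5-(methoxymethoxy)-2,3-dihydro-4H-chromen-4-one | COc1ccc([C@@H]2CC(=O)c3c(cc(OC)cc3OCOC)O2)cc1OC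
F6 | step 4 | (2S)-2-(3,4-dimethoxyphenyl)-5-hydroxy-7-methoxy-2,3-dihydro-4H-chromen-4-one | COc1ccc([C@@H]2CC(=O)c3c(cc(OC)cc3O)O2)cc1OC
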